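**Assumptions (one line each)**
- Core numbering follows the lignan convention (C1 carries the aryl group, C2 the CH2OH, C3 the CHO; ring A is the fused benzene ring, ring B the dihydro ring); the target is then (1S,2R), trans.
- The (Ra,R,R) antipode of the spiro-bis(oxazoline) ligand is taken to give (S)-7; if the sense is opposite, the mirror-image ligand is used.
- 4-(Benzyloxy)-3-hydroxybenzaldehyde is bought (otherwise one extra step from 3,4-dihydroxybenzaldehyde).

**Retrosynthetic overview**
1. Target ⇐ debenzylation, allylic oxidation and ester reduction of a trans-1-aryl-1,2-dihydronaphthalene-2,3-diester.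
2. Ring B (C3=C4) ⇐ intramolecular Wittig reaction of a phosphine–maleate ylide with the ring A aldehyde; C2 is set trans by base equilibration.
3. C8a–C1 bond and the C1 stereocentre ⇐ [3,3] shift of an aryl allyl ether, which places carbon at the hindered position next to the ring A oxygen.
4. Key bond: the aryl C–O bond of that ether, made enantioselectively by copper-carbene O–H insertion of the ring A phenol into a vinyl diazo ester; its stereocentre is relayed to C1.
5. Vinyl diazo ester ⇐ veratraldehyde + dimethyl maleate. Both aryl rings are bought; ring B is the only ring formed (step 5).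

**Route**

Step 1
Reactants: 1 3,4-dimethoxybenzaldehyde; 2 dimethyl maleate
Product: 4 dimethyl (E)-2-(3,4-dimethoxybenzylidene)butanedioate, via phosphonium ylide 3 (not isolated)
Conditions: PBu3 (1.2 equiv), THF, 25 to 50 °C
Reagents that add atoms: none
Why: The phosphine adds to the maleate and a proton shift gives ester-stabilised ylide 3, which undergoes Wittig olefination with the aldehyde to the (E)-arylidene succinate; no stereocentre is formed.

Step 2
Reactants: 4 dimethyl (E)-2-(3,4-dimethoxybenzylidene)butanedioate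
Product: 5 dimethyl (E)-2-diazo-3-(3,4-dimethoxybenzylidene)butanedioate
Conditions: p-ABSA (1.3 equiv), DBU (1.5 equiv), MeCN, 0 to 25 °C
Reagents that add atoms: 4-acetamidobenzenesulfonyl azide (p-ABSA), CC(=O)Nc1ccc(cc1)S(=O)(=O)N=[N+]=[N-]
Why: Regitz diazo transfer to the methylene that is both α to an ester and allylic; the aryl group cis to the diazo carbon slows cyclisation of the vinyl diazo ester to a pyrazole.

Step 3
Reactants: 5 dimethyl (E)-2-diazo-3-(3,4-dimethoxybenzylidene)butanedioate; 6 4-(benzyloxy)-3-hydroxybenzaldehyde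
Product: 7 dimethyl (2S,3E)-2-[2-(benzyloxy)-5-formylphenoxy]-3-(3,4-dimethoxybenzylidene)butanedioate
Conditions: CuCl (5 mol%), (Ra,R,R)-7,7'-bis(4-phenyl-4,5-dihydrooxazol-2-yl)-1,1'-spirobiindane (6 mol%), NaB[3,5-(CF3)2C6H3]4 (6 mol%), 5 Å MS, CH2Cl2, 25 °C, slow addition of 5
Reagents that add atoms: none
Why: Proposed new method: the monovalent copper carbene from 5 is attacked by the phenol oxygen at the carbene carbon (the vinylogous carbon is substituted by the aryl group), and the copper-bound oxonium ylide/enol is protonated inside the chiral ligand pocket, which sets the (S) C–O stereocentre that is later relayed to C1; the closest known reaction type is the copper- or palladium-catalysed enantioselective carbenoid O–H insertion of phenols into α-alkyl- and α-aryl-α-diazo esters, not yet shown for an α-alkenyl diazo ester.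

Step 4
Reactants: 7 dimethyl (2S,3E)-2-[2-(benzyloxy)-5-formylphenoxy]-3-(3,4-dimethoxybenzylidene)butanedioate
Product: 9 dimethyl (Z)-2-{(S)-[3-(benzyloxy)-6-formyl-2-hydroxyphenyl](3,4-dimethoxyphenyl)methyl}but-2-enedioate, via ortho-dienone 8 (not isolated)
Conditions: Eu(fod)3 (10 mol%; fod = 6,6,7,7,8,8,8-heptafluoro-2,2-dimethyloctane-3,5-dionate), PhMe, 80 °C
Reagents that add atoms: none
Why: Aromatic Claisen rearrangement to the only free ortho carbon; the shift is suprafacial and runs through the conformer with the ether C–H eclipsing the alkene (ester outward, avoiding allylic strain with the cis aryl group), so (S)-7 gives (S)-C1 and the (Z)-diester, and the two ester groups on the allyl unit accelerate the shift.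

Step 5
Reactants: 9 dimethyl (Z)-2-{(S)-[3-(benzyloxy)-6-formyl-2-hydroxyphenyl](3,4-dimethoxyphenyl)methyl}but-2-enedioate
Product: 11 dimethyl (1S)-7-(benzyloxy)-1-(3,4-dimethoxyphenyl)-8-hydroxy-1,2-dihydronaphthalene-2,3-dicarboxylate (C2 epimers), via phosphonium ylide 10 (not isolated)
Conditions: PBu3 (1.2 equiv), THF (0.03 M), 25 to 50 °C
Reagents that add atoms: none
Why: PBu3 adds to the unsubstituted maleate carbon, proton transfer (relayed by the neighbouring phenol) gives stabilised ylide 10, and intramolecular Wittig olefination with the ring A aldehyde closes ring B; C2 forms as a mixture that is corrected in step 6.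

Step 6
Reactants: 11 dimethyl (1S)-7-(benzyloxy)-1-(3,4-dimethoxyphenyl)-8-hydroxy-1,2-dihydronaphthalene-2,3-dicarboxylate (C2 epimers)
Product: 12 dimethyl (1S,2R)-7-(benzyloxy)-1-(3,4-dimethoxyphenyl)-8-methoxy-1,2-dihydronaphthalene-2,3-dicarboxylate
Conditions: MeI (3 equiv), K2CO3 (3 equiv), DMF, 25 °C; then NaOMe (0.2 equiv), MeOH, 25 °C
Reagents that add atoms: iodomethane, CI
Why: Williamson O-methylation of the phenol, then base equilibration of the ester α-centre C2 to the trans isomer, expected to be favoured because it places the C1 aryl and C2 ester groups pseudo-diaxial, away from the C8 methoxy and C3 ester groups.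

Step 7
Reactants: 12 dimethyl (1S,2R)-7-(benzyloxy)-1-(3,4-dimethoxyphenyl)-8-methoxy-1,2-dihydronaphthalene-2,3-dicarboxylate
Product: 13 [(1S,2R)-7-(benzyloxy)-1-(3,4-dimethoxyphenyl)-8-methoxy-1,2-dihydronaphthalene-2,3-diyl]dimethanol
Conditions: i-Bu2AlH (6 equiv), CH2Cl2, −78 to 0 °C; aqueous potassium sodium tartrate
Reagents that add atoms: none
Why: Hydride reduction of both esters to the diol, 1,2-selective at the conjugated ester; the stereocentres are not touched.

Step 8
Reactants: 13 [(1S,2R)-7-(benzyloxy)-1-(3,4-dimethoxyphenyl)-8-methoxy-1,2-dihydronaphthalene-2,3-diyl]dimethanol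
Product: 14 (1S,2R)-7-(benzyloxy)-1-(3,4-dimethoxyphenyl)-2-(hydroxymethyl)-8-methoxy-1,2-dihydronaphthalene-3-carbaldehyde
Conditions: MnO2 (15 equiv), CH2Cl2, 25 °C, stopped at full conversion
Reagents that add atoms: none
Why: Chemoselective allylic oxidation; MnO2 oxidises the allylic alcohol to the conjugated aldehyde and leaves the saturated primary alcohol.

Step 9
Reactants: 14 (1S,2R)-7-(benzyloxy)-1-(3,4-dimethoxyphenyl)-2-(hydroxymethyl)-8-methoxy-1,2-dihydronaphthalene-3-carbaldehyde
Product: 15 vitekwangin B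
Conditions: BCl3 (3 equiv), C6HMe5 (5 equiv), CH2Cl2, −78 °C; MeOH quench
Reagents that add atoms: none
Why: Lewis-acid cleavage of the aryl benzyl ether with pentamethylbenzene as cation scavenger; at −78 °C the methyl ethers, the enal and both stereocentres are left alone.

**Compound list**
1 | 3,4-dimethoxybenzaldehyde | COc1ccc(C=O)cc1OC | starting material
2 | dimethyl maleate | COC(=O)/C=C\C(=O)OC | starting material
3 | dimethyl 2-(tributyl-λ5-phosphanylidene)butanedioate | CCCCP(CCCC)(CCCC)=C(CC(=O)OC)C(=O)OC | intermediate (not isolated)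
4 | dimethyl (E)-2-(3,4-dimethoxybenzylidene)butanedioate | COC(=O)C/C(=C\c1ccc(OC)c(OC)c1)C(=O)OC | intermediate
5 | dimethyl (E)-2-diazo-3-(3,4-dimethoxybenzylidene)butanedioate | COC(=O)C(=[N+]=[N-])/C(=C\c1ccc(OC)c(OC)c1)C(=O)OC | intermediate
6 | 4-(benzyloxy)-3-hydroxybenzaldehyde | O=Cc1ccc(OCc2ccccc2)c(O)c1 | starting material
7 | dimethyl (2S,3E)-2-[2-(benzyloxy)-5-formylphenoxy]-3-(3,4-dimethoxybenzylidene)butanedioate | COC(=O)[C@@H](Oc1cc(C=O)ccc1OCc1ccccc1)/C(=C\c1ccc(OC)c(OC)c1)C(=O)OC | intermediate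
8 | dimethyl (Z)-2-{[3-(benzyloxy)-6-formyl-2-oxocyclohexa-3,5-dien-1-yl](3,4-dimethoxyphenyl)methyl}but-2-enedioate (methine as in 9; ring sp3 carbon not assigned, lost on enolisation) | O=C1C(OCc2ccccc2)=CC=C(C=O)C1[C@H](c1ccc(OC)c(OC)c1)/C(C(=O)OC)=C/C(=O)OC | intermediate (not isolated)
9 | dimethyl (Z)-2-{(S)-[3-(benzyloxy)-6-formyl-2-hydroxyphenyl](3,4-dimethoxyphenyl)methyl}but-2-enedioate | COC(=O)/C=C(\C(=O)OC)[C@@H](c1ccc(OC)c(OC)c1)c1c(O)c(OCc2ccccc2)ccc1C=O | intermediate
10 | dimethyl 2-{(S)-[3-(benzyloxy)-6-formyl-2-hydroxyphenyl](3,4-dimethoxyphenyl)methyl}-3-(tributyl-λ5-phosphanylidene)butanedioate | COC(=O)C(=P(CCCC)(CCCC)CCCC)C(C(=O)OC)[C@@H](c1ccc(OC)c(OC)c1)c1c(O)c(OCc2ccccc2)ccc1C=O | intermediate (not isolated)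
11 | dimethyl (1S)-7-(benzyloxy)-1-(3,4-dimethoxyphenyl)-8-hydroxy-1,2-dihydronaphthalene-2,3-dicarboxylate (C2 epimers) | COc1ccc([C@H]2c3c(ccc(OCc4ccccc4)c3O)C=C(C(=O)OC)C2C(=O)OC)cc1OC | intermediate
12 | dimethyl (1S,2R)-7-(benzyloxy)-1-(3,4-dimethoxyphenyl)-8-methoxy-1,2-dihydronaphthalene-2,3-dicarboxylate | COc1ccc([C@H]2c3c(ccc(OCc4ccccc4)c3OC)C=C(C(=O)OC)[C@@H]2C(=O)OC)cc1OC | intermediate
13 | [(1S,2R)-7-(benzyloxy)-1-(3,4-dimethoxyphenyl)-8-methoxy-1,2-dihydronaphthalene-2,3-diyl]dimethanol | COc1ccc([C@H]2c3c(ccc(OCc4ccccc4)c3OC)C=C(CO)[C@@H]2CO)cc1OC | intermediate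
14 | (1S,2R)-7-(benzyloxy)-1-(3,4-dimethoxyphenyl)-2-(hydroxymethyl)-8-methoxy-1,2-dihydronaphthalene-3-carbaldehyde | COc1ccc([C@H]2c3c(ccc(OCc4ccccc4)c3OC)C=C(C=O)[C@@H]2CO)cc1OC | intermediate
15 | vitekwangin B, (1S,2R)-1-(3,4-dimethoxyphenyl)-7-hydroxy-2-(hydroxymethyl)-8-methoxy-1,2-dihydronaphthalene-3-carbaldehyde | COc1ccc([C@H]2c3c(ccc(O)c3OC)C=C(C=O)[C@@H]2CO)cc1OC | target

**Step count and risks**
Total steps: 9. Longest linear sequence: 9 (1 → 15); phenol 6 enters at step 3.

Most likely to fail: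

Step 3 (proposed new step). Risks are low enantioselectivity, carbene side reactions (cyclopropene or pyrazole formation, attack on the aldehyde) and loss of configuration at the acidic ether C–H. Fallback with known chemistry, setting out from 4 and returning at 7: the lithium dienolate of 4 (LiN(SiMe3)2, THF, −78 °C) is hydroxylated with the appropriate antipode of (camphorsulfonyl)oxaziridine to dimethyl (2R,3E)-2-hydroxy-3-(3,4-dimethoxybenzylidene)butanedioate F1. Mitsunobu etherification of F1 with 6 (PPh3, DIAD, PhMe, 0 °C) then gives 7 with inversion.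

Step 4. Risks are incomplete chirality transfer, migration toward the para position through the blocked ortho carbon, and lactonisation or oxa-Michael closure of the new phenol onto the diester. Fallback, setting out from 6 and returning at 12, builds the C8a–C1 bond by cross-coupling and a photoenolisation/Diels–Alder reaction. Bromination of 6 (Br2, NaOAc, AcOH) gives 4-(benzyloxy)-2-bromo-3-hydroxybenzaldehyde F2, and methylation (MeI, K2CO3, DMF) gives 4-(benzyloxy)-2-bromo-3-methoxybenzaldehyde F3. Suzuki coupling of F3 with bought 2-(3,4-dimethoxybenzyl)-4,4,5,5-tetramethyl-1,3,2-dioxaborolane (Pd(OAc)2, SPhos, K3PO4, PhMe–H2O, 80 °C) gives 4-(benzyloxy)-2-(3,4-dimethoxybenzyl)-3-methoxybenzaldehyde F4. Irradiation of F4 at 365 nm with dimethyl fumarate in the presence of Ti(Oi-Pr)4 and a TADDOL ligand gives dimethyl (1S)-7-(benzyloxy)-1-(3,4-dimethoxyphenyl)-4-hydroxy-8-methoxy-1,2,3,4-tetrahydronaphthalene-2,3-dicarboxylate F5. Dehydration (TsOH, PhMe, 60 °C) and NaOMe equilibration then give 12.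

Step 5. Risks are aldol-type trapping of the zwitterion instead of ylide formation, and phenol addition to the maleate. Fallback, setting out from 9 and returning at 12, replaces the phosphine annulation by reduction and a Stobbe-type condensation. Neutral methylation (MeI, Ag2O, CH2Cl2) gives dimethyl (Z)-2-{(S)-[3-(benzyloxy)-6-formyl-2-methoxyphenyl](3,4-dimethoxyphenyl)methyl}but-2-enedioate F6. Alkene-selective hydrogenation (H2, RhCl(PPh3)3, PhH, 25 °C) gives dimethyl 2-{(S)-[3-(benzyloxy)-6-formyl-2-methoxyphenyl](3,4-dimethoxyphenyl)methyl}butanedioate F7. NaOMe in MeOH then effects intramolecular aldol condensation of the ester α-methylene with the aldehyde and equilibrates C2, giving 12.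

**Further compounds**
F1 | step 3 | dimethyl (2R,3E)-2-hydroxy-3-(3,4-dimethoxybenzylidene)butanedioate | COC(=O)[C@H](O)/C(=C\c1ccc(OC)c(OC)c1)C(=O)OC
F2 | step 4 | 4-(benzyloxy)-2-bromo-3-hydroxybenzaldehyde | Oc1c(Br)c(C=O)ccc1OCc1ccccc1
F3 | step 4 | 4-(benzyloxy)-2-bromo-3-methoxybenzaldehyde | COc1c(Br)c(C=O)ccc1OCc1ccccc1
F4 | step 4 | 4-(benzyloxy)-2-(3,4-dimethoxybenzyl)-3-methoxybenzaldehyde | COc1ccc(Cc2c(C=O)ccc(OCc3ccccc3)c2OC)cc1OC
F5 | step 4 | dimethyl (1S)-7-(benzyloxy)-1-(3,4-dimethoxyphenyl)-4-hydroxy-8-methoxy-1,2,3,4-tetrahydronaphthalene-2,3-dicarboxylate | COc1ccc([C@H]2c3c(ccc(OCc4ccccc4)c3OC)C(O)C(C(=O)OC)C2C(=O)OC)cc1OC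
F6 | step 5 | dimethyl (Z)-2-{(S)-[3-(benzyloxy)-6-formyl-2-methoxyphenyl](3,4-dimethoxyphenyl)methyl}but-2-enedioate | COC(=O)/C=C(\C(=O)OC)[C@@H](c1ccc(OC)c(OC)c1)c1c(OC)c(OCc2ccccc2)ccc1C=O
F7 | step 5 | dimethyl 2-{(S)-[3-(benzyloxy)-6-formyl-2-methoxyphenyl](3,4-dimethoxyphenyl)methyl}butanedioate | COC(=O)CC(C(=O)OC)[C@@H](c1ccc(OC)c(OC)c1)c1c(OC)c(OCc2ccccc2)ccc1C=O
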